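## Retrosynthetic overview

- C–O disconnection at the carbinol carbon: the hydroxy-enedione is the hydrolysed ortho-quinol of a 4-methoxy-2-prenylphenol. The target therefore goes back to 3-(5-hydroxy-2-methoxy-4-prenylphenyl)-7-methoxycoumarin by enantioselective ortho-hydroxylative dearomatisation.
- Biaryl C–C disconnection: 3-bromo-7-methoxycoumarin plus the boronate of 5-bromo-4-methoxy-2-prenylphenol (Suzuki).
- Building blocks: 7-methoxycoumarin + Br2; 3-bromo-4-methoxyphenol + prenyl bromide.
- Ring order: the coumarin is bought intact; the six-membered carbocycle is carried as a benzene ring and dearomatised only in the last step (no ring is built de novo).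

Assumption: phenoxide salt forms and catalytic-cycle species are not numbered; Oxone is counted as its active salt KHSO5; racemic compound 2 is drawn as one enantiomer of the trans pair.

## Route

Step 1
Reactants: 1 7-methoxy-2H-chromen-2-one (7-methoxycoumarin)
Product: 3 3-bromo-7-methoxy-2H-chromen-2-one, via trans-3,4-dibromo-7-methoxychroman-2-one 2 (not isolated)
Conditions: Br2 (1.05 equiv), CH2Cl2, 0 °C to rt; then Et3N (1.5 equiv), 0 °C to rt
Reagents that add atoms: bromine, BrBr
Why: Bromination–dehydrobromination: Br2 adds across the electron-rich, styrene-like C3=C4 bond and Et3N then removes the acidic C3–H with loss of the benzylic C4 bromide (E1cB), which leaves bromine only at C3; no stereocentre remains.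

Step 2
Reactants: 4 3-bromo-4-methoxyphenol; 5 1-bromo-3-methylbut-2-ene (prenyl bromide)
Product: 6 5-bromo-4-methoxy-2-(3-methylbut-2-en-1-yl)phenol
Conditions: NaH (1.0 equiv), toluene, 0 °C; then 5 (1.0 equiv), rt, 16 h
Reagents that add atoms: none
Why: ortho-C-alkylation of a phenoxide (SN2): the tightly ion-paired sodium phenoxide in non-polar toluene attacks the primary carbon of 5 through its ortho carbon and re-aromatises, and of the two ortho positions only C6 is free of the flanking bromine; no stereocentre is formed.

Step 3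
Reactants: 6 5-bromo-4-methoxy-2-(3-methylbut-2-en-1-yl)phenol; 3 3-bromo-7-methoxy-2H-chromen-2-one
Product: 8 3-[5-hydroxy-2-methoxy-4-(3-methylbut-2-en-1-yl)phenyl]-7-methoxy-2H-chromen-2-one, via aryl pinacol boronate 7 (not isolated)
Conditions: B2pin2 (1.1 equiv), XPhos Pd G2 (2 mol %), KOAc (3 equiv), degassed dioxane, 90 °C; then 3 (1.0 equiv), aq. K3PO4 (3 equiv), 80 °C
Reagents that add atoms: bis(pinacolato)diboron, CC1(C)OB(OC1(C)C)B1OC(C)(C)C(C)(C)O1 (supplies the Bpin group of 7; no atom of it remains in 8)
Why: Miyaura borylation followed in the same pot by Suzuki–Miyaura coupling: the aryl bromide is borylated under weak-base conditions that leave the phenol and the prenyl group alone, and the activated vinylic C–Br bond of 3 then couples under mild phosphate base (hydroxide is avoided because it would ring-contract 3); no stereocentre is formed.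

Step 4
Reactants: 8 3-[5-hydroxy-2-methoxy-4-(3-methylbut-2-en-1-yl)phenyl]-7-methoxy-2H-chromen-2-one
Product: 10 (5R)-5-hydroxy-2-(7-methoxy-2-oxo-2H-chromen-3-yl)-5-(3-methylbut-2-en-1-yl)cyclohex-2-ene-1,4-dione, via (R)-ortho-quinol methyl dienol ether 9 (not isolated)
Conditions: pre-catalyst C* = sodium 2-iodo-5-methyl-3-{[1-(mesitylamino)-1-oxopropan-2-yl]oxy}benzenesulfonate (10 mol %; the enantiomer that delivers the (R)-ortho-quinol), powdered Oxone (1.2 equiv KHSO5), n-Bu4NHSO4 (10 mol %), Na2SO4, EtOAc, 25 °C; then 0.5 M aq. HCl, THF, 0 °C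
Reagents that add atoms: potassium peroxymonosulfate (active part of Oxone), [K+].[O-]S(=O)(=O)OO; water, O
Why: Proposed new method: catalytic enantioselective ortho-hydroxylative phenol dearomatisation by a chiral iodine(V) species made in situ — Oxone oxidises iodoarene C* to a cyclic IBS-type λ5-iodane, phenol 8 exchanges onto iodine trans to the sulfonate oxygen and so directly beside the lactamide arm, and the iodyl oxygen is passed intramolecularly ([2,3]-type ligand coupling, I(V) to I(III)) to the prenyl-bearing ortho carbon C4′ (the other ortho carbon C6′ is shielded by the twisted coumarinyl group, and oxygen delivered from the phenol-bound iodine cannot reach the para carbon); the N–H···O=I hydrogen bond holds the oxo ligand on the amide side and the mesityl wall of the chosen enantiomer lets the phenoxide present only the Re face of C4′ (C5′ > C3′ > CH2), which sets (R); protonolysis frees 9, Oxone returns I(III) to I(V), and dilute acid hydrolyses the dienol methyl ether of 9 to the C1 ketone of 10 without touching the quaternary carbinol; the closest known reaction types are the stoichiometric chiral λ5-iodane (and achiral SIBX) hydroxylative dearomatisation of 2-alkylphenols to ortho-quinols and the achiral IBS/Oxone-catalysed ortho-oxygenation of phenols; C* can be made from either lactate, and the observed sense of induction decides which is used.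

## Compound list

1 | 7-methoxy-2H-chromen-2-one (7-methoxycoumarin) | COc1ccc2ccc(=O)oc2c1 | starting material
2 | trans-3,4-dibromo-7-methoxychroman-2-one (racemic, one enantiomer drawn) | O=C1Oc2cc(OC)ccc2[C@H](Br)[C@H]1Br | intermediate
3 | 3-bromo-7-methoxy-2H-chromen-2-one | COc1ccc2cc(Br)c(=O)oc2c1 | intermediate
4 | 3-bromo-4-methoxyphenol | COc1ccc(O)cc1Br | starting material
5 | 1-bromo-3-methylbut-2-ene (prenyl bromide) | CC(C)=CCBr | starting material
6 | 5-bromo-4-methoxy-2-(3-methylbut-2-en-1-yl)phenol | COc1cc(CC=C(C)C)c(O)cc1Br | intermediate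
7 | 4-methoxy-2-(3-methylbut-2-en-1-yl)-5-(4,4,5,5-tetramethyl-1,3,2-dioxaborolan-2-yl)phenol | COc1cc(CC=C(C)C)c(O)cc1B1OC(C)(C)C(C)(C)O1 | intermediate
8 | 3-[5-hydroxy-2-methoxy-4-(3-methylbut-2-en-1-yl)phenyl]-7-methoxy-2H-chromen-2-one | COc1ccc2cc(-c3cc(O)c(CC=C(C)C)cc3OC)c(=O)oc2c1 | intermediate
9 | (6R)-6-hydroxy-4-methoxy-3-(7-methoxy-2-oxo-2H-chromen-3-yl)-6-(3-methylbut-2-en-1-yl)cyclohexa-2,4-dien-1-one | COc1ccc2cc(C3=CC(=O)[C@@](O)(CC=C(C)C)C=C3OC)c(=O)oc2c1 | intermediate
10 | (5R)-5-hydroxy-2-(7-methoxy-2-oxo-2H-chromen-3-yl)-5-(3-methylbut-2-en-1-yl)cyclohex-2-ene-1,4-dione | COc1ccc2cc(C3=CC(=O)[C@@](O)(CC=C(C)C)CC3=O)c(=O)oc2c1 | target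

## Step count and risks

Total steps: 4 (steps 1–4). Longest linear sequence: 3 (4 → 6 → 8 → 10); step 1 is a one-step side branch.

Steps most likely to fail:

1. Step 4 (the proposed new catalytic asymmetric dearomatisation). The risks are low enantioselectivity, poor catalyst turnover, and loss of the methoxy group to give the para-quinone. Fallback with known chemistry, setting out from 8 and coming back at 10: 8 is treated with stoichiometric achiral SIBX (stabilised IBX) in THF at rt, which is the established ortho-hydroxylative dearomatisation of 2-alkylphenols. This gives racemic 6-hydroxy-4-methoxy-3-(7-methoxy-2-oxo-2H-chromen-3-yl)-6-(3-methylbut-2-en-1-yl)cyclohexa-2,4-dien-1-one F4, which is not isolated. The same dilute aqueous HCl work-up hydrolyses it to racemic 5-hydroxy-2-(7-methoxy-2-oxo-2H-chromen-3-yl)-5-(3-methylbut-2-en-1-yl)cyclohex-2-ene-1,4-dione F5. Preparative chiral SFC on an amylose phase then separates 10 from (5S)-5-hydroxy-2-(7-methoxy-2-oxo-2H-chromen-3-yl)-5-(3-methylbut-2-en-1-yl)cyclohex-2-ene-1,4-dione F6, with the assignment checked by ECD and optical rotation.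

2. Step 2 (direct ortho-C-prenylation). The risks are competing O-prenylation, double alkylation and a modest yield. Fallback setting out from 4 and coming back at 6: the C–C bond is made by cross-coupling instead of phenoxide alkylation. Compound 4 is iodinated at its only unhindered ortho position (NIS, cat. TsOH, MeCN, rt) to give 5-bromo-2-iodo-4-methoxyphenol F1. A chemoselective Stille coupling at the C–I bond with tributyl(3-methylbut-2-en-1-yl)stannane (Pd(PPh3)4, DMF, 80 °C) then delivers the linear prenyl arene 6. The C–Br bond is left for step 3, and any 1,1-dimethylallyl isomer is removed by chromatography.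

3. Step 3 (telescoped borylation/Suzuki coupling). The risks are protodeboronation of the electron-rich ortho-alkoxy boronate and base-induced degradation of 3. Fallback setting out from 6 and coming back at 8: the coumarin ring is built onto the aryl fragment instead of forming the biaryl bond, so 3 and step 1 are no longer needed. Pd-catalysed cyanomethylation of 6 (Me3SiCH2CN, ZnF2, Pd2(dba)3/Xantphos, DMF, 90 °C) gives 2-[5-hydroxy-2-methoxy-4-(3-methylbut-2-en-1-yl)phenyl]acetonitrile F2. Knoevenagel condensation of this nitrile with commercial 2-hydroxy-4-methoxybenzaldehyde (piperidine, EtOH, reflux) and in-situ addition of the phenol to the nitrile gives 3-[5-hydroxy-2-methoxy-4-(3-methylbut-2-en-1-yl)phenyl]-7-methoxy-2H-chromen-2-imine F3. Brief treatment with dilute aqueous HCl at rt hydrolyses the imine to lactone 8.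

## Further compounds

F1 | step 2 | 5-bromo-2-iodo-4-methoxyphenol | COc1cc(I)c(O)cc1Br
F2 | step 3 | 2-[5-hydroxy-2-methoxy-4-(3-methylbut-2-en-1-yl)phenyl]acetonitrile | COc1cc(CC=C(C)C)c(O)cc1CC#N
F3 | step 3 | 3-[5-hydroxy-2-methoxy-4-(3-methylbut-2-en-1-yl)phenyl]-7-methoxy-2H-chromen-2-imine | COc1ccc2C=C(c3cc(O)c(CC=C(C)C)cc3OC)C(=N)Oc2c1
F4 | step 4 | racemic 6-hydroxy-4-methoxy-3-(7-methoxy-2-oxo-2H-chromen-3-yl)-6-(3-methylbut-2-en-1-yl)cyclohexa-2,4-dien-1-one | COc1ccc2cc(C3=CC(=O)C(O)(CC=C(C)C)C=C3OC)c(=O)oc2c1
F5 | step 4 | racemic 5-hydroxy-2-(7-methoxy-2-oxo-2H-chromen-3-yl)-5-(3-methylbut-2-en-1-yl)cyclohex-2-ene-1,4-dione | COc1ccc2cc(C3=CC(=O)C(O)(CC=C(C)C)CC3=O)c(=O)oc2c1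
F6 | step 4 | (5S)-5-hydroxy-2-(7-methoxy-2-oxo-2H-chromen-3-yl)-5-(3-methylbut-2-en-1-yl)cyclohex-2-ene-1,4-dione | COc1ccc2cc(C3=CC(=O)[C@](O)(CC=C(C)C)CC3=O)c(=O)oc2c1
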